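**Plan**
- Cuts: the 4'-O-benzyl and 7-O-methyl groups are removed first. The C5–C6 bond of ring A is then cut, which unfolds the benzene ring into the 2-pyranone of a pyrano[4,3-b]pyran-4,5-dione. Next come O1–C2, C2–C3 and C4–C4a of ring C, and last C8–C8a and the lactone C–O bond.
- Enabling feature: in ring A the oxygens on C5, C7 and C8a stand 1,3,5, like the carbonyls of a poly-β-keto chain, and C6 and C8 carry OMe. C8a is already etherified by O1 of ring C. A 2-pyranone holds this chain in masked, uncharged form, with C5 as lactone carbonyl, C7 as enol carbon and a CH2OMe group on C7 as the future C6.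
- Forward order: the monocyclic 4-hydroxy-2-pyranone comes first. Ring C follows by C-acylation, aroyl shift and cyclodehydration, and ring B arrives with the aroyl chloride. Ring A comes last, by lactone opening and Claisen reclosure.
- End game: methylation of the unchelated 7-OH, then hydrogenolysis of the benzyl ether.
- Stereochemistry: the target has no stereocentre and no stereogenic double bond. The labile methine carbons met on the way are erased by enolisation or aromatisation.

Key step: step 6

Assumption: 1,3-dimethoxyacetone 1 is taken as a catalogue chemical. Atoms are numbered as in the flavone, which matches the pyrano[4,3-b]pyran numbering except that lactone O6 is replaced by C6.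

**Step 1**
Reactants: 1 1,3-dimethoxyacetone
Product: 2 [(1,3-dimethoxyprop-1-en-2-yl)oxy]trimethylsilane (E/Z mixture)
Conditions: Me3SiOTf (1.1 equiv), Et3N (1.3 equiv), Et2O, 0 °C to rt; distillation
Reagents that add atoms: trimethylsilyl triflate, C[Si](C)(C)OS(=O)(=O)C(F)(F)F
Why: Soft enolisation with a silyl triflate and a tertiary amine is the standard silyl enol ether synthesis; the ketone is symmetrical, so only one regioisomer can form, and the double-bond geometry does not matter because this bond ends up inside a ring.

**Step 2**
Reactants: 2 [(1,3-dimethoxyprop-1-en-2-yl)oxy]trimethylsilane; 3 malonyl dichloride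
Product: 4 4-hydroxy-5-methoxy-6-(methoxymethyl)-2H-pyran-2-one
Conditions: Et2O, −78 °C to rt
Reagents that add atoms: none
Why: This is the known [3+3] cyclocondensation of silyl enol ethers with malonyl dichloride, in which C-acylation at the enol ether carbon and O-acylation of the resulting enol close the lactone, and the preformed enol ether avoids the self-condensation of malonyl dichloride that dominates with free ketones.

**Step 3**
Reactants: 4 4-hydroxy-5-methoxy-6-(methoxymethyl)-2H-pyran-2-one; 5 methoxyacetyl chloride
Product: 7 4-hydroxy-5-methoxy-3-(methoxyacetyl)-6-(methoxymethyl)-2H-pyran-2-one, via enol ester 6 (not isolated)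
Conditions: Et3N (2.2 equiv), toluene, 0 °C to rt; then DMAP (0.2 equiv), 90 °C; 1 M HCl wash
Reagents that add atoms: none
Why: O-acylation followed by DMAP-catalysed O-to-C acyl migration (Fries-type rearrangement of an enol ester) is the usual entry to 3-acyl-4-hydroxy-2-pyranones; C3 is the only free nucleophilic carbon because C5 is blocked by OMe, and the chelated β-tricarbonyl is the thermodynamic sink.

**Step 4**
Reactants: 7 4-hydroxy-5-methoxy-3-(methoxyacetyl)-6-(methoxymethyl)-2H-pyran-2-one; 8 4-benzyloxybenzoyl chloride
Product: 10 3-[3-(4-benzyloxyphenyl)-2-methoxy-3-oxopropanoyl]-4-hydroxy-5-methoxy-6-(methoxymethyl)-2H-pyran-2-one, via aroyl enol ester 9 (not isolated)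
Conditions: Et3N (1.1 equiv), THF, 0 °C; then LiN(SiMe3)2 (3.3 equiv), −78 to 0 °C; 1 M HCl
Reagents that add atoms: none
Why: This is a one-pot O-aroylation and Baker–Venkataraman rearrangement, in which the enolate of the methoxyacetyl side chain attacks the neighbouring aroyl ester through a six-membered transition state, the doubly stabilised dianion of 10 drives the shift, and the non-nucleophilic amide base spares the lactone and the activated ester.

**Step 5**
Reactants: 10 3-[3-(4-benzyloxyphenyl)-2-methoxy-3-oxopropanoyl]-4-hydroxy-5-methoxy-6-(methoxymethyl)-2H-pyran-2-one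
Product: 11 2-(4-benzyloxyphenyl)-3,8-dimethoxy-7-(methoxymethyl)-4H,5H-pyrano[4,3-b]pyran-4,5-dione
Conditions: H2SO4 (cat.), AcOH, 60 °C
Reagents that add atoms: none
Why: Acid-catalysed cyclodehydration of the 1,3-diketone is the closing step of the Baker–Venkataraman flavone synthesis and the known way from 3-(β-ketoacyl)-4-hydroxy-2-pyranones to pyranopyrandiones; the C4 hydroxyl adds 6-exo-trig to the aroyl carbonyl, water is lost, and the benzyl ether, lactone and methyl ethers tolerate catalytic acid at this temperature.

**Step 6**
Reactants: 11 2-(4-benzyloxyphenyl)-3,8-dimethoxy-7-(methoxymethyl)-4H,5H-pyrano[4,3-b]pyran-4,5-dione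
Product: 13 4'-benzyloxy-5,7-dihydroxy-3,6,8-trimethoxyflavone, via ring-opened keto ester 12 (not isolated)
Conditions: Mg(OMe)2 (4 equiv, from Mg turnings), MeOH, reflux, Ar; then 2 M HCl
Reagents that add atoms: none
Why: Methoxide adds to the lactone carbonyl C5 of the uncharged 2-pyranone, the C5–O6 bond breaks and keto ester 12 appears as its magnesium dienolate; proton exchange in methanol moves the enolate from the C8 side to the methoxymethyl side of the C7 ketone, this carbon (the future C6) attacks the ester on C4a, methoxide leaves, C5–C6 is formed, and two enolisations turn the cyclic trione into the benzene ring. The closest known reaction type is the Mg(OMe)2-induced opening and Claisen (Dieckmann-type) reclosure of 6-alkyl-2-pyranones and fused 2-pyranones to phloroglucinol derivatives, the laboratory counterpart of polyketide aromatisation. Ring A closes in the 6-(enolendo)-exo-trig mode, which is allowed for enolates, and no stereocentre is created because the labile C8 methine of 12 becomes an arene carbon. C-acylation at the ester must outrun return to the lactone, attack on C4 and methoxide addition at C2 of ring C: relactonisation is reversible and only regenerates 11, C4 is the unreactive vinylogous ester carbonyl of a 4-pyranone, C2 is deactivated by the 4-benzyloxyphenyl and 3-methoxy donors, and magnesium bridging the C4 and ester carbonyls activates the ester while the α-methoxy group acidifies the C6 protons. Formation of the aromatic magnesium phenolate makes the closure irreversible and should drain all these equilibria towards 13. Because O1 never leaves C8a, only the C5 and C7 oxygens appear as free hydroxyls, and even a transient opening of ring C would be harmless, since the opened ring A is symmetric about the C4a–C7 axis and the acidic work-up can only reclose it to the same flavone.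

**Step 7**
Reactants: 13 4'-benzyloxy-5,7-dihydroxy-3,6,8-trimethoxyflavone
Product: 14 4'-benzyloxy-5-hydroxy-3,6,7,8-tetramethoxyflavone
Conditions: Me2SO4 (1.05 equiv), K2CO3 (1.5 equiv), acetone, reflux
Reagents that add atoms: dimethyl sulfate, COS(=O)(=O)OC
Why: In this Williamson-type O-methylation under weak base the 5-OH is tied up in a hydrogen bond to the C4 carbonyl and is far less acidic and nucleophilic than the 7-OH, which is the classical basis of partial methylation of 5,7-dihydroxyflavones, and one equivalent of the small electrophile keeps the reaction at the monoether.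

**Step 8**
Reactants: 14 4'-benzyloxy-5-hydroxy-3,6,7,8-tetramethoxyflavone
Product: 15 calycopterin (5,4'-dihydroxy-3,6,7,8-tetramethoxyflavone)
Conditions: H2 (1 atm), 10% Pd/C, EtOAc–MeOH, rt
Reagents that add atoms: none
Why: Catalytic hydrogenolysis cleaves only the benzylic C–O bond, since the tetrasubstituted C2=C3 bond of the chromone and the methyl ethers are inert at ambient pressure and temperature.

**Compound list**
1 | 1,3-dimethoxyacetone | COCC(=O)COC | starting material
2 | [(1,3-dimethoxyprop-1-en-2-yl)oxy]trimethylsilane (E/Z mixture, geometry not carried on) | COCC(=COC)O[Si](C)(C)C | intermediate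
3 | malonyl dichloride | O=C(Cl)CC(Cl)=O | starting material
4 | 4-hydroxy-5-methoxy-6-(methoxymethyl)-2H-pyran-2-one | COCC1=C(OC)C(O)=CC(=O)O1 | intermediate
5 | methoxyacetyl chloride | COCC(Cl)=O | starting material
6 | 5-methoxy-6-(methoxymethyl)-2-oxo-2H-pyran-4-yl methoxyacetate | COCC1=C(OC)C(OC(=O)COC)=CC(=O)O1 | intermediate
7 | 4-hydroxy-5-methoxy-3-(methoxyacetyl)-6-(methoxymethyl)-2H-pyran-2-one | COCC1=C(OC)C(O)=C(C(=O)COC)C(=O)O1 | intermediate
8 | 4-benzyloxybenzoyl chloride | O=C(Cl)c1ccc(OCc2ccccc2)cc1 | starting material
9 | 5-methoxy-3-(methoxyacetyl)-6-(methoxymethyl)-2-oxo-2H-pyran-4-yl 4-(benzyloxy)benzoate | COCC1=C(OC)C(OC(=O)c2ccc(OCc3ccccc3)cc2)=C(C(=O)COC)C(=O)O1 | intermediate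
10 | 3-[3-(4-benzyloxyphenyl)-2-methoxy-3-oxopropanoyl]-4-hydroxy-5-methoxy-6-(methoxymethyl)-2H-pyran-2-one (diketo tautomer drawn; methine labile, racemic) | COCC1=C(OC)C(O)=C(C(=O)C(OC)C(=O)c2ccc(OCc3ccccc3)cc2)C(=O)O1 | intermediate
11 | 2-(4-benzyloxyphenyl)-3,8-dimethoxy-7-(methoxymethyl)-4H,5H-pyrano[4,3-b]pyran-4,5-dione | COCC1=C(OC)C2=C(C(=O)O1)C(=O)C(OC)=C(O2)c1ccc(OCc3ccccc3)cc1 | intermediate
12 | methyl 6-(4-benzyloxyphenyl)-2-(1,3-dimethoxy-2-oxopropyl)-5-methoxy-4-oxo-4H-pyran-3-carboxylate (methine labile, racemic) | COCC(=O)C(OC)C1=C(C(=O)OC)C(=O)C(OC)=C(O1)c1ccc(OCc2ccccc2)cc1 | intermediate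
13 | 4'-benzyloxy-5,7-dihydroxy-3,6,8-trimethoxyflavone | COc1c(O)c(OC)c2oc(-c3ccc(OCc4ccccc4)cc3)c(OC)c(=O)c2c1O | intermediate
14 | 4'-benzyloxy-5-hydroxy-3,6,7,8-tetramethoxyflavone | COc1c(OC)c(O)c2c(=O)c(OC)c(-c3ccc(OCc4ccccc4)cc3)oc2c1OC | intermediate
15 | calycopterin | COc1c(OC)c(O)c2c(=O)c(OC)c(-c3ccc(O)cc3)oc2c1OC | target

**Step count**
Total step count: 8. Longest linear sequence: 8 steps (1 to 15); compounds 3, 5 and 8 are bought.

**Steps most likely to fail**

**Step 6.** The enolate may stay on its more acidic C8 side, so that the Claisen closure is slower than return to the lactone. Long heating would then let methoxide add to C2 of ring C and cut off the aroyl unit by retro-Claisen fragmentation. The fallback splits the cascade into two operations and removes the nucleophilic base from the ring-closing event.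
- Starting from 11, NaOMe (1.1 equiv) in MeOH–THF at 0 °C with a cold AcOH quench should stop at the ring-opened keto ester 12, which is isolated.
- LiN(SiMe3)2 (3.5 equiv) in THF, −78 to 0 °C, then removes the C8 proton and one C6 proton.
- The terminal carbanion of this dianion is the more reactive site, as in β-dicarbonyl dianions. It closes onto the ester in a Dieckmann condensation without free methoxide at the outset.
- Acidification rejoins the route at 13. No compound outside the list is made (F0).

**Step 2.** Protodesilylation of the enol ether by the acid liberated during the condensation, and self-condensation of malonyl dichloride through its ketene, may consume both partners before the ring closes. The fallback builds the same pyranone from a linear triketide.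
- Starting from 5, MeNHOMe·HCl and Et3N in CH2Cl2 should give N,2-dimethoxy-N-methylacetamide F1.
- The dianion of commercial methyl 4-methoxyacetoacetate (NaH, then n-BuLi, THF, 0 °C) is acylated at its γ-carbon by F1. The chelated tetrahedral adduct prevents over-reaction, and the product should be methyl 4,6-dimethoxy-3,5-dioxohexanoate F2.
- DBU in toluene at reflux lactonises F2 through the C5 enol oxygen, and the route is rejoined at 4.

**Step 4.** The activated aroyl enol ester may pass its acyl group to an external nucleophile. The amide base may also deprotonate the C6 methoxymethyl group instead of the side chain, so that cleavage back to the acylpyranone outruns the acyl shift. The fallback brings in ring B at the aldehyde oxidation level.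
- Starting from 7, a piperidine-catalysed Claisen–Schmidt condensation with commercial 4-benzyloxybenzaldehyde (CHCl3, reflux, removal of water) should give (Z)-3-[3-(4-benzyloxyphenyl)-2-methoxyprop-2-enoyl]-4-hydroxy-5-methoxy-6-(methoxymethyl)-2H-pyran-2-one F3.
- I2 (cat.) in DMSO at 120 °C then brings about oxa-Michael closure. This gives 2-(4-benzyloxyphenyl)-3,8-dimethoxy-7-(methoxymethyl)-2,3-dihydro-4H,5H-pyrano[4,3-b]pyran-4,5-dione F4.
- F4 is dehydrogenated in the same pot, as in the chalcone-to-flavone oxidation. The route is rejoined at 11, and 9, 10 and step 5 are bypassed.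

**Further compounds**
F0 | step 6 | none | none
F1 | step 2 | N,2-dimethoxy-N-methylacetamide | COCC(=O)N(C)OC
F2 | step 2 | methyl 4,6-dimethoxy-3,5-dioxohexanoate (methine labile, racemic) | COCC(=O)C(OC)C(=O)CC(=O)OC
F3 | step 4 | (Z)-3-[3-(4-benzyloxyphenyl)-2-methoxyprop-2-enoyl]-4-hydroxy-5-methoxy-6-(methoxymethyl)-2H-pyran-2-one | COCC1=C(OC)C(O)=C(C(=O)/C(OC)=C/c2ccc(OCc3ccccc3)cc2)C(=O)O1
F4 | step 4 | 2-(4-benzyloxyphenyl)-3,8-dimethoxy-7-(methoxymethyl)-2,3-dihydro-4H,5H-pyrano[4,3-b]pyran-4,5-dione (racemic diastereomer mixture, both centres erased on oxidation) | COCC1=C(OC)C2=C(C(=O)O1)C(=O)C(OC)C(O2)c1ccc(OCc3ccccc3)cc1
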